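**Plan**

- The target is the achiral flavonol 6,8-diprenylquercetin. The retrosynthesis first opens ring C at O1–C2 (cyclodehydration) and then cuts C4a–C4 and C3–C4 together.
- This works because C4 is a single carbonyl carbon lying between C4a of the symmetrical, fully substituted phloroglucinol ring A and the oxygen-bearing C3. It can therefore enter as carbon monoxide between an aryl iodide carbon and the α-carbon of an α-alkoxy ketone, and the two oxygens flanking C4a are equivalent.
- Ring A is cut further at its two aryl–prenyl bonds and the C–I bond, back to phloroglucinol tris-MOM ether. The ring B ketone comes from 2-chloro-3',4'-dihydroxyacetophenone.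
- Forward: ring A is built by three directed lithiations (steps 1–4) and the ring B ketone is made (steps 5–6). The chain C4a–C4–C3–C2 is joined in one carbonylative coupling (step 7), and ring C closes last during global deprotection (step 8).
- Stereochemistry: the target has no stereocentre. The centres at C3 of the diketone and at C2/C3 of the hemiketal are transient and vanish when ring C aromatises.

Key step: step 7

Remark: MOM is methoxymethyl; flavone numbering (O1, C2–C4, C4a, C5–C8, C8a; rings A, B and C) is used throughout, and compounds with transient stereocentres are drawn without configuration.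

**Route**

Step 1
Reactants: 1 phloroglucinol
Product: 2 1,3,5-tris(methoxymethoxy)benzene
Conditions: NaH (3.6 equiv), MOMCl (3.6 equiv), DMF, 0 °C → rt
Reagents that add atoms: chloromethyl methyl ether (MOMCl), COCCl
Why: Threefold Williamson-type O-alkylation of the phenoxide with the hard electrophile MOMCl in DMF should give the tris-acetal with little C-alkylation and installs the groups that direct all later lithiations.

Step 2
Reactants: 2 1,3,5-tris(methoxymethoxy)benzene; 3 prenyl bromide (1-bromo-3-methylbut-2-ene)
Product: 5 1,3,5-tris(methoxymethoxy)-2-(3-methylbut-2-en-1-yl)benzene, via aryllithium 4 (not isolated)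
Conditions: nBuLi (1.1 equiv), THF, 0 °C; then CuI (10 mol%), 3 (1.2 equiv), −78 °C → rt
Reagents that add atoms: none
Why: Directed ortho-metalation at a ring position flanked by two MOM-oxy groups gives aryllithium 4, which should be alkylated at the primary carbon of prenyl bromide (copper-catalysed SN2 allylic substitution) to give the linear prenyl arene.

Step 3
Reactants: 5 1,3,5-tris(methoxymethoxy)-2-(3-methylbut-2-en-1-yl)benzene; 3 prenyl bromide
Product: 7 1,3,5-tris(methoxymethoxy)-2,4-bis(3-methylbut-2-en-1-yl)benzene, via aryllithium 6 (not isolated)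
Conditions: nBuLi (1.15 equiv), THF, 0 °C; then CuI (10 mol%), 3 (1.3 equiv), −78 °C → rt
Reagents that add atoms: none
Why: A second directed ortho-metalation is expected at either of the two equivalent ring hydrogens, each doubly activated by flanking MOM-oxy groups and therefore kinetically favoured over the benzylic–allylic CH2, and the same copper-catalysed allylation then installs the second prenyl group.

Step 4
Reactants: 7 1,3,5-tris(methoxymethoxy)-2,4-bis(3-methylbut-2-en-1-yl)benzene
Product: 9 2-iodo-1,3,5-tris(methoxymethoxy)-4,6-bis(3-methylbut-2-en-1-yl)benzene, via aryllithium 8 (not isolated)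
Conditions: nBuLi (1.2 equiv), THF, 0 °C; then I2 (1.3 equiv), THF, −78 °C; aq. Na2S2O3
Reagents that add atoms: iodine, II
Why: A third directed ortho-metalation removes the last ring hydrogen, and iodinolysis of the aryllithium at −78 °C, where iodine should not add to the trisubstituted alkenes, places the iodide between two MOM-oxy groups.

Step 5
Reactants: 10 2-chloro-1-(3,4-dihydroxyphenyl)ethanone
Product: 12 1-(3,4-dihydroxyphenyl)-2-hydroxyethanone, via formate ester 11 (not isolated)
Conditions: HCO2Na (5 equiv), HCO2H (1 equiv), EtOH–H2O 4:1, reflux, argon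
Reagents that add atoms: sodium formate, [Na+].[O-]C=O
Why: SN2 displacement of the activated α-chloride by formate, followed by solvolysis of the labile formate ester in the same pot (the formate route from α-halo ketones to α-hydroxy ketones), should proceed in a weakly acidic buffer that keeps the catechol un-ionised and thus protected from O-alkylation and air oxidation.

Step 6
Reactants: 12 1-(3,4-dihydroxyphenyl)-2-hydroxyethanone
Product: 13 1-[3,4-bis(methoxymethoxy)phenyl]-2-(methoxymethoxy)ethanone
Conditions: MOMCl (4.5 equiv), iPr2NEt (6 equiv), nBu4NI (cat.), CH2Cl2–DMF, 0 → 40 °C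
Reagents that add atoms: chloromethyl methyl ether (MOMCl), COCCl
Why: Amine-mediated MOM ether formation should cap both phenols and the primary ketol hydroxyl without enolising the ketone, giving an α-alkoxy ketone whose protecting groups all fall in the final acid step.

Step 7
Reactants: 9 2-iodo-1,3,5-tris(methoxymethoxy)-4,6-bis(3-methylbut-2-en-1-yl)benzene; 13 1-[3,4-bis(methoxymethoxy)phenyl]-2-(methoxymethoxy)ethanone; 14 carbon monoxide
Product: 15 1-[3,4-bis(methoxymethoxy)phenyl]-2-(methoxymethoxy)-3-[2,4,6-tris(methoxymethoxy)-3,5-bis(3-methylbut-2-en-1-yl)phenyl]propane-1,3-dione (racemic)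
Conditions: Pd(OAc)2 (5 mol%), Xantphos (7.5 mol%), K3PO4 (3 equiv), 13 (1.5 equiv), CO (5 bar), 1,4-dioxane, 90 °C; then aq. NH4Cl
Reagents that add atoms: none
Why: Zerovalent palladium, formed in situ from Pd(OAc)2 and Xantphos under CO, inserts into the C–I bond of 9, CO migratory insertion gives the 2,6-dioxygenated aroylpalladium iodide (C4a–C4), and the phosphate-generated potassium enolate of 13 binds at palladium and is released by C–C reductive elimination (C3–C4), the acidic product being held as its potassium enolate until work-up. The closest known reaction type is the palladium-catalysed carbonylative α-arylation of aryl alkyl ketones with aryl iodides to 1,3-diketones. No ring is closed here, and the only new stereocentre, C3 of 15, is formed racemic and enolisable and disappears when ring C aromatises, so it needs no control. Carbonylative coupling must beat direct α-arylation: the two ortho MOM-oxy groups crowd the arylpalladium and slow direct aryl–enolate coupling while CO insertion relieves strain, and the CO pressure and the wide-bite-angle ligand, which speeds acyl–carbon reductive elimination, act in the same direction. C-acylation must beat O-acylation: elimination from the carbon-bound palladium enolate gives the diketone, and excess phosphate deprotonates the product so that it is not acylated a second time. The prenyl groups are meta to the C–Pd bond and trisubstituted, so Heck-type insertion should not interfere, and the MOM acetals are inert to the mild base.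

Step 8
Reactants: 15 1-[3,4-bis(methoxymethoxy)phenyl]-2-(methoxymethoxy)-3-[2,4,6-tris(methoxymethoxy)-3,5-bis(3-methylbut-2-en-1-yl)phenyl]propane-1,3-dione
Product: 18 2-(3,4-dihydroxyphenyl)-3,5,7-trihydroxy-6,8-bis(3-methylbut-2-en-1-yl)-4H-chromen-4-one (6,8-diprenylquercetin), via hexahydroxy diketone 16 (not isolated), via cyclic hemiketal 17 (not isolated)
Conditions: 3 M aq. HCl–MeOH (1:4), 50 °C, argon
Reagents that add atoms: none
Why: Acid-catalysed acetal exchange with methanol should remove all six MOM groups as dimethoxymethane, after which either of the two equivalent ortho phenols of ring A adds to the ring B ketone (6-exo-trig hemiketalisation) and loss of water from hemiketal 17 aromatises the pyranone, as in the acid cyclodehydration of o-hydroxyaryl 1,3-diketones to flavones, with moderate acid strength and temperature chosen to spare the prenyl groups.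

**Compound list**

1 | phloroglucinol (benzene-1,3,5-triol) | Oc1cc(O)cc(O)c1 | starting material
2 | 1,3,5-tris(methoxymethoxy)benzene | COCOc1cc(OCOC)cc(OCOC)c1 | intermediate
3 | prenyl bromide (1-bromo-3-methylbut-2-ene) | CC(C)=CCBr | starting material
4 | [2,4,6-tris(methoxymethoxy)phenyl]lithium | [Li]c1c(OCOC)cc(OCOC)cc1OCOC | intermediate
5 | 1,3,5-tris(methoxymethoxy)-2-(3-methylbut-2-en-1-yl)benzene | CC(C)=CCc1c(OCOC)cc(OCOC)cc1OCOC | intermediate
6 | [2,4,6-tris(methoxymethoxy)-3-(3-methylbut-2-en-1-yl)phenyl]lithium | [Li]c1c(OCOC)cc(OCOC)c(CC=C(C)C)c1OCOC | intermediate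
7 | 1,3,5-tris(methoxymethoxy)-2,4-bis(3-methylbut-2-en-1-yl)benzene | CC(C)=CCc1c(OCOC)cc(OCOC)c(CC=C(C)C)c1OCOC | intermediate
8 | [2,4,6-tris(methoxymethoxy)-3,5-bis(3-methylbut-2-en-1-yl)phenyl]lithium | [Li]c1c(OCOC)c(CC=C(C)C)c(OCOC)c(CC=C(C)C)c1OCOC | intermediate
9 | 2-iodo-1,3,5-tris(methoxymethoxy)-4,6-bis(3-methylbut-2-en-1-yl)benzene | CC(C)=CCc1c(OCOC)c(CC=C(C)C)c(OCOC)c(I)c1OCOC | intermediate
10 | 2-chloro-1-(3,4-dihydroxyphenyl)ethanone (2-chloro-3',4'-dihydroxyacetophenone) | O=C(CCl)c1ccc(O)c(O)c1 | starting material
11 | 2-(3,4-dihydroxyphenyl)-2-oxoethyl formate | O=COCC(=O)c1ccc(O)c(O)c1 | intermediate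
12 | 1-(3,4-dihydroxyphenyl)-2-hydroxyethanone | OCC(=O)c1ccc(O)c(O)c1 | intermediate
13 | 1-[3,4-bis(methoxymethoxy)phenyl]-2-(methoxymethoxy)ethanone | COCOCC(=O)c1ccc(OCOC)c(OCOC)c1 | intermediate
14 | carbon monoxide | [C-]#[O+] | starting material
15 | 1-[3,4-bis(methoxymethoxy)phenyl]-2-(methoxymethoxy)-3-[2,4,6-tris(methoxymethoxy)-3,5-bis(3-methylbut-2-en-1-yl)phenyl]propane-1,3-dione (racemic) | CC(C)=CCc1c(OCOC)c(CC=C(C)C)c(OCOC)c(C(=O)C(OCOC)C(=O)c2ccc(OCOC)c(OCOC)c2)c1OCOC | intermediate
16 | 1-(3,4-dihydroxyphenyl)-2-hydroxy-3-[2,4,6-trihydroxy-3,5-bis(3-methylbut-2-en-1-yl)phenyl]propane-1,3-dione (racemic) | CC(C)=CCc1c(O)c(CC=C(C)C)c(O)c(C(=O)C(O)C(=O)c2ccc(O)c(O)c2)c1O | intermediate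
17 | 2-(3,4-dihydroxyphenyl)-2,3,5,7-tetrahydroxy-6,8-bis(3-methylbut-2-en-1-yl)-2,3-dihydro-4H-chromen-4-one (stereoisomer mixture) | CC(C)=CCc1c(O)c(CC=C(C)C)c2OC(O)(c3ccc(O)c(O)c3)C(O)C(=O)c2c1O | intermediate
18 | 2-(3,4-dihydroxyphenyl)-3,5,7-trihydroxy-6,8-bis(3-methylbut-2-en-1-yl)-4H-chromen-4-one (6,8-diprenylquercetin, CNP0196011.0) | CC(C)=CCc1c(O)c(CC=C(C)C)c2oc(-c3ccc(O)c(O)c3)c(O)c(=O)c2c1O | target

**Step count**

Total: 8 steps. Longest linear sequence: 6 steps (steps 1, 2, 3, 4, 7, 8); the two-step ketone branch (steps 5, 6) joins at step 7.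

**Steps most likely to fail**

1. Step 7. The crowded aroylpalladium intermediate may be captured too slowly by the enolate. O-acylation to an enol ester, loss of the acyl group to adventitious water, or non-carbonylative arylation could then take over. The fallback sets out from 7 and builds the same C4a–C4 and C3–C4 bonds stepwise, with C4 supplied by DMF. Lithiation of 7 as in step 4 gives aryllithium 8, and a DMF quench should give 2,4,6-tris(methoxymethoxy)-3,5-bis(3-methylbut-2-en-1-yl)benzaldehyde F1. Ketone 13 is deprotonated with LiN(SiMe3)2 (THF, −78 °C) to its chelated lithium (Z)-enolate F2. Aldol addition of this enolate to F1 should give 1-[3,4-bis(methoxymethoxy)phenyl]-3-hydroxy-2-(methoxymethoxy)-3-[2,4,6-tris(methoxymethoxy)-3,5-bis(3-methylbut-2-en-1-yl)phenyl]propan-1-one F3 as a diastereomer mixture. Dess–Martin oxidation (NaHCO3, CH2Cl2, rt) of the β-hydroxy ketone then returns to the route at diketone 15.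

2. Step 8. Under protic acid a freed phenol at C5 or C7 may add across a neighbouring prenyl double bond (2,2-dimethylchroman formation), or HCl or methanol may add to the alkenes before acetal cleavage and ring closure are complete. The fallback sets out from 15 and separates deprotection from cyclisation. ZnBr2 and n-PrSH in CH2Cl2 at 0 °C cleave the MOM acetals by Lewis acid activation and thiol capture, without free protic acid and within minutes. This should give the hexahydroxy diketone 16, where the route is rejoined. In this variant 16 is isolated under argon and closed to 18 through hemiketal 17 by warming with NaOAc in AcOH (60–80 °C), a buffered cyclodehydration too weakly acidic to engage the prenyl groups.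

3. Step 3. Deprotonation may occur in part at the benzylic–allylic CH2 of the first prenyl group (lateral metalation) or stay incomplete, giving hard-to-separate mixtures of mono-, di- and side-chain-alkylated arenes. The fallback sets out from 2 and generates the aryllithium by halogen–lithium exchange instead of deprotonation. NBS (2 equiv, MeCN, 0 °C) should give 2,4-dibromo-1,3,5-tris(methoxymethoxy)benzene F4. One equivalent of nBuLi (THF, −78 °C) exchanges a single bromine to give [3-bromo-2,4,6-tris(methoxymethoxy)phenyl]lithium F5. Alkylation with prenyl bromide 3 (CuI cat.) then gives 2-bromo-1,3,5-tris(methoxymethoxy)-4-(3-methylbut-2-en-1-yl)benzene F6. A second bromine–lithium exchange at −78 °C, far faster than any C–H deprotonation, returns to the route at aryllithium 6, which is prenylated to 7 as in step 3.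

**Further compounds**

F1 | step 7 | 2,4,6-tris(methoxymethoxy)-3,5-bis(3-methylbut-2-en-1-yl)benzaldehyde | CC(C)=CCc1c(OCOC)c(CC=C(C)C)c(OCOC)c(C=O)c1OCOC
F2 | step 7 | lithium (Z)-1-[3,4-bis(methoxymethoxy)phenyl]-2-(methoxymethoxy)ethen-1-olate (lithium enolate of 13) | [Li]O/C(=C\OCOC)c1ccc(OCOC)c(OCOC)c1
F3 | step 7 | 1-[3,4-bis(methoxymethoxy)phenyl]-3-hydroxy-2-(methoxymethoxy)-3-[2,4,6-tris(methoxymethoxy)-3,5-bis(3-methylbut-2-en-1-yl)phenyl]propan-1-one (diastereomer mixture) | CC(C)=CCc1c(OCOC)c(CC=C(C)C)c(OCOC)c(C(O)C(OCOC)C(=O)c2ccc(OCOC)c(OCOC)c2)c1OCOC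
F0 | step 8 | none | none
F4 | step 3 | 2,4-dibromo-1,3,5-tris(methoxymethoxy)benzene | COCOc1cc(OCOC)c(Br)c(OCOC)c1Br
F5 | step 3 | [3-bromo-2,4,6-tris(methoxymethoxy)phenyl]lithium | [Li]c1c(OCOC)cc(OCOC)c(Br)c1OCOC
F6 | step 3 | 2-bromo-1,3,5-tris(methoxymethoxy)-4-(3-methylbut-2-en-1-yl)benzene | CC(C)=CCc1c(OCOC)cc(OCOC)c(Br)c1OCOC
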